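## Structural features

The target is an isoflavone. Benzo ring A (C4a to C8a, hydroxyls on C5 and C7) is fused to pyranone ring C (O1, C2–H, C3, C4=O), and C3 carries aryl ring B through the C3–C1' bond. Ring B is 1,3,4,5-tetrasubstituted: a free hydroxyl on C3', a methoxyl on C4' and an (E)-3-hydroxy-3-methylbut-1-enyl chain on C5'. This placing of OH and OMe is the reverse of that in vanillin. There is no stereocentre, so no neighbouring stereocentres have to be related; the only stereochemical element is the E double bond of the side chain. The fragile group is the tertiary alcohol, which is allylic and conjugated with ring B and so ionises readily in acid (dehydration, solvolysis). The three phenols and C2 of ring C, a vinylogous ester carbon open to hard nucleophiles, also need care. The real difficulty is order and chemoselectivity: ring C must be built onto a trioxygenated ring A while ring B keeps a latent handle at C5', the two ring-B oxygens must be differentiated, and the acid-labile chain must arrive after the last acidic operation. The key step uses two facts: C4 is a single carbon bridging C3 and C4a, so it can come from carbon monoxide, and ring A descends from a symmetric 3,5-dioxygenated aryl ether whose two positions ortho to O1 are identical and each activated by three oxygens.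

## Logic of the disconnections

19 to 16 and 18. The C5'–C(alkenyl) bond is cut. The tertiary allylic alcohol then enters in the last step, after every acidic operation, and the only stereochemical element leaves with it. What remains is a flat chloro-isoflavone triol. The forward step must couple an electron-rich, ortho-substituted aryl chloride with retention of the E geometry while three phenols are free.

18 to 17. The C–B bond is cut. A syn, terminal-selective borylation of the alkyne fixes the E geometry in one step from a bulk chemical. The forward step must tolerate the free tertiary hydroxyl and put boron on the terminal carbon only.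

16 to 15. The three O–CH2 acetal bonds are cut. Removing the MOM groups at this point confines the acidic deprotection to a molecule that has no acid-sensitive group. The forward step asks only that the chromone and the C–Cl bond survive methanolic acid.

15 to 13 and 14. The C3–C4 and C4–C4a bonds are cut, which opens ring C and removes the carbonyl carbon as 14. The tricyclic core falls back to an acyclic enol triflate that carries both aryl rings in the correct connectivity. The forward step must insert 14 before any direct C–H coupling, acylate the ortho carbon of the aryloxy ring, and leave the C–Cl bond alone.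

13 to 11 (through 12). The O–S bond is cut. The triflate is the enol form of a ketone, so the whole problem reduces to an α-aryloxy ketone. The forward step must give the Z enol derivative, in which sulfonate oxygen and aryloxy oxygen are on the same side.

11 to 8 and 10. The O–CH2 bond (the later O1–C2 bond) is cut. This is the convergent point: ring B with its two-carbon unit meets ring A in a simple etherification. The forward step needs O-alkylation of an electron-rich phenol in preference to C-alkylation.

10 to 9. Two O–CH2 acetal bonds are cut. Ring A comes from a symmetric triol of negligible cost. The forward step is a statistical double protection and depends on chromatographic separation.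

8 to 6 (through 7), then 6 to 5 to 4. The C–Br bond and then the C–CH3 bond (the later C2 carbon) are cut, with an adjustment of oxidation level. This brings the bromoketone back to a benzaldehyde. The bromination must not release acid, because of the MOM ether. It is done before ring A is present, so the very electron-rich ring never meets an electrophilic bromine source.

4 to 3 to 2 to 1. The O–CH2 (MOM), O–CH3 and again O–CH3 bonds are cut. The required pattern (OMe para, protected OH meta to the carbon chain) is obtained from the commercial chloro-aldehyde by moving the methyl group from one oxygen to the other. The forward steps need a chelation-controlled demethylation and a methylation that distinguishes the two catechol hydroxyls by acidity.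

## Other disconnections considered

Alternative 1: The C4a–C5 bond is cut, so ring A is made from an open chain. In the forward step Mg(OMe)2 in methanol cyclises the triketo ester A1 by Claisen attack of its C6 on the ester carbonyl, giving the acylphloroglucinol A2. Ring C would then be closed by a one-carbon insertion at the benzylic methylene, and the endgame would follow the chosen plan.
- In favour: the condensation is a known, biomimetic reaction type. A2 is the classical isoflavone precursor. No pressure equipment or new catalysis is needed. No palladium step precedes the last one, so a bromide can be carried, which makes the final Suzuki coupling easier than with the chloride of 16. On these points of precedent and of the final coupling the alternative is the better plan.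
- Against: A1 is a sensitive polycarbonyl compound that needs several polyanion acylations. It can also cyclise in the aldol sense, and its benzylic methylene offers a further enolisation site. The route constructs a ring that 9 supplies ready-made, and A2 is in any case within reach of a one-step Hoesch-type C-acylation of 9.
- Comparison: both plans use the symmetry of ring A equally well, so neither has a regiochemical question there. Mechanistically the alternative is safer. In step count and convergence it is clearly worse, because the chain assembly and the separate closure of ring C add steps without adding selectivity.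

Alternative 2: The C3–C4 and O1–C2 bonds are cut. In the forward step [Cp*RhCl2]2 (trivalent rhodium) with Cu(OAc)2 activates the formyl C–H of salicylaldehyde A3 under direction by the phenol and adds it, with the O–H, across silylalkyne A4 to give the 2-silylchromone A5. Protodesilylation at C2 follows.
- In favour: this is a known reaction class. It is convergent and joins both halves while forming ring C. A3 arises from a protection that leaves only the hydrogen-bonded hydroxyl free, which is cleaner than the statistical step 7 of the chosen plan. Trivalent rhodium does not insert into C–Br, so a bromide can be used. A4 needs about two steps from the ring-B aldehyde, against five from 4 to 13. On step count before the key step, on the quality of the ring-A protection and on the final coupling the alternative is the equal or the better.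
- Against: the orientation of insertion (silicon next to oxygen, aryl at C3) is not assured for an electron-rich aryl(silyl)alkyne, and the reverse orientation leads to a flavone skeleton. The alkyne may lose silicon under Cu(OAc)2 at the reaction temperature. The formyl group is flanked by an ortho MOM ether and may decarbonylate. Two equivalents of Cu(OAc)2 and an extra desilylation step are needed.
- Comparison: in the chosen plan the C2–H/C3-aryl pattern is fixed by the constitution of 11, so no regiochemical question arises at ring C. The alternative is at least as short overall and has precedent for its reaction class, but carries a regiochemical risk at the ring-forming step.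

Alternative 3: Only the C4–C4a bond is cut, with C4 already attached to C3 as a carboxyl group. In the forward step trifluoroacetic anhydride converts acid A6 into a mixed anhydride that acylates the ortho carbon of the symmetric bis(benzyloxy)phenoxy ring, giving A7.
- In favour: this is classical Friedel–Crafts chemistry of a known type. It uses the same symmetric, triply activated carbon as the chosen plan and needs no metal and no carbon monoxide. It can be run cold and tolerates a bromide. On precedent and on the final coupling it is the better plan.
- Against: A6 needs its own sequence (homologation of ring B to the arylacetic level, C-formylation, enol activation, addition–elimination by the phenol, ester cleavage), and its geometry must place carboxyl and aryloxy on the same side. The acidic medium excludes MOM ethers. Benzyl ethers then have to be removed by a Lewis acid, not by hydrogenolysis, because of C–Br and C2=C3, and this puts the C4' methyl ether at some risk. The anhydride may also C-acylate the electron-rich ring intermolecularly.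
- Comparison: the chosen key step is the carbonylative counterpart of this closure. It introduces the C4 carbon and forms both of its bonds in one operation from a ketone-derived triflate, which saves the separate construction of the carboxyl carbon and keeps MOM protection. The alternative gives up that economy for certainty, and in shortened form it serves as the fallback for the key step.

Key step: step 10

Remark on the chemistry: the structures of 13, 14 and 15 are mutually consistent and need no correction. In 13 the descriptor Z means that the triflate oxygen and the aryloxy oxygen are cis, which is the arrangement ring closure requires. The ring-B pattern of 19 is the reverse of that of 1, which is why steps 1 and 2 move the methyl group. Assumption: 18 is made in one step, not purchased, and 5 is formed as a racemate whose stereocentre is erased in step 5.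

## Route

Step 1
Reactants: 1 5-chlorovanillin (3-chloro-4-hydroxy-5-methoxybenzaldehyde)
Product: 2 3-chloro-4,5-dihydroxybenzaldehyde
Conditions: AlCl3, pyridine, CH2Cl2, reflux; then 2 M HCl
Reagents that add atoms: none
Why: Lewis-acid demethylation of an aryl methyl ether with a free ortho hydroxyl, which proceeds through an aluminium chelate with transfer of the methyl group to pyridine; the aldehyde and the aryl chloride are inert.

Step 2
Reactants: 2 3-chloro-4,5-dihydroxybenzaldehyde
Product: 3 3-chloro-5-hydroxy-4-methoxybenzaldehyde
Conditions: MeI (1.1 equiv), Li2CO3, DMF, 40 °C
Reagents that add atoms: iodomethane, CI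
Why: Williamson etherification under acidity control: the hydroxyl on C4 (para to the formyl group, ortho to chlorine) is the more acidic, so the weak base Li2CO3 should ionise and methylate that oxygen only.

Step 3
Reactants: 3 3-chloro-5-hydroxy-4-methoxybenzaldehyde
Product: 4 3-chloro-4-methoxy-5-(methoxymethoxy)benzaldehyde
Conditions: MOMCl, iPr2NEt, CH2Cl2, 0 °C to rt
Reagents that add atoms: chloromethyl methyl ether, COCCl
Why: O-alkylation of the remaining phenol to a MOM acetal, which is stable to the organometallic, basic and palladium steps ahead and is removed by mild acid.

Step 4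
Reactants: 4 3-chloro-4-methoxy-5-(methoxymethoxy)benzaldehyde
Product: 5 1-[3-chloro-4-methoxy-5-(methoxymethoxy)phenyl]ethan-1-ol (racemic)
Conditions: MeMgBr, THF, 0 °C; aq. NH4Cl
Reagents that add atoms: methylmagnesium bromide, C[Mg]Br
Why: Grignard addition to the aldehyde; the carbinol stereocentre is formed without control (racemate) and is erased in step 5, and the aryl chloride does not react at 0 °C.

Step 5
Reactants: 5 1-[3-chloro-4-methoxy-5-(methoxymethoxy)phenyl]ethan-1-ol
Product: 6 1-[3-chloro-4-methoxy-5-(methoxymethoxy)phenyl]ethan-1-one
Conditions: MnO2 (activated, excess), CH2Cl2, rt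
Reagents that add atoms: none
Why: Oxidation of an electron-rich benzylic alcohol on MnO2 under neutral, heterogeneous conditions that leave the MOM acetal untouched.

Step 6
Reactants: 6 1-[3-chloro-4-methoxy-5-(methoxymethoxy)phenyl]ethan-1-one
Product: 8 2-bromo-1-[3-chloro-4-methoxy-5-(methoxymethoxy)phenyl]ethan-1-one, via trimethylsilyl enol ether 7 (not isolated)
Conditions: LiN(SiMe3)2, TMSCl, THF, −78 °C; solvent exchange; then NBS, THF, 0 °C
Reagents that add atoms: N-bromosuccinimide, O=C1CCC(=O)N1Br
Why: Electrophilic bromination of a silyl enol ether; the ketone has a single enolisable position, the bromide is formed without release of HBr so the MOM ether is safe, and the enol ether reacts with NBS far faster than the acyl-deactivated ring.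

Step 7
Reactants: 9 phloroglucinol (benzene-1,3,5-triol)
Product: 10 3,5-bis(methoxymethoxy)phenol
Conditions: MOMCl (2.0 equiv), iPr2NEt, DMF, 0 °C to rt; chromatography
Reagents that add atoms: chloromethyl methyl ether, COCCl
Why: Statistical O-alkylation of three equivalent hydroxyls; the bis-ether should be separable from the mono- and tris-ethers, which can be recycled, and the cost of 9 makes the moderate efficiency acceptable.

Step 8
Reactants: 8 2-bromo-1-[3-chloro-4-methoxy-5-(methoxymethoxy)phenyl]ethan-1-one; 10 3,5-bis(methoxymethoxy)phenol
Product: 11 2-[3,5-bis(methoxymethoxy)phenoxy]-1-[3-chloro-4-methoxy-5-(methoxymethoxy)phenyl]ethan-1-one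
Conditions: K2CO3, acetone, reflux
Reagents that add atoms: none
Why: Williamson ether synthesis with a highly reactive α-bromoketone (SN2); K2CO3 in acetone favours O- over C-alkylation of the phenoxide.

Step 9
Reactants: 11 2-[3,5-bis(methoxymethoxy)phenoxy]-1-[3-chloro-4-methoxy-5-(methoxymethoxy)phenyl]ethan-1-one
Product: 13 (Z)-2-[3,5-bis(methoxymethoxy)phenoxy]-1-[3-chloro-4-methoxy-5-(methoxymethoxy)phenyl]ethenyl trifluoromethanesulfonate, via lithium Z-enolate 12 (not isolated)
Conditions: LiN(SiMe3)2, THF, −78 °C; then Comins' reagent, −78 to 0 °C; chromatography on Et3N-deactivated silica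
Reagents that add atoms: N-(5-chloropyridin-2-yl)-1,1,1-trifluoro-N-(trifluoromethylsulfonyl)methanesulfonamide (Comins' reagent), FC(F)(F)S(=O)(=O)N(c1ccc(Cl)cn1)S(=O)(=O)C(F)(F)F
Why: Enol triflation of a ketone enolate: lithium bridges the enolate oxygen and the aryloxy oxygen, and allylic 1,3-strain between the aryl group and the aryloxy group acts in the same direction, so the Z enolate should dominate and be trapped on oxygen with retention of geometry.

Step 10
Reactants: 13 (Z)-2-[3,5-bis(methoxymethoxy)phenoxy]-1-[3-chloro-4-methoxy-5-(methoxymethoxy)phenyl]ethenyl trifluoromethanesulfonate; 14 carbon monoxide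
Product: 15 3-[3-chloro-4-methoxy-5-(methoxymethoxy)phenyl]-5,7-bis(methoxymethoxy)-4H-chromen-4-one
Conditions: Pd(OAc)2 (10 mol %), 1,3-bis(diphenylphosphino)propane (12 mol %), CsO2CCMe3 (2 equiv), CO (5 bar), DMF, 90 °C
Reagents that add atoms: none
Why: Proposed new method: zerovalent palladium formed in situ from Pd(OAc)2 and the diphosphine should add oxidatively to the C–OTf bond of 13 with retention of the Z geometry, and insertion of CO should give a cationic acyl complex of divalent palladium whose acyl carbon (the later C4) is cis to the aryloxy oxygen. The acyl group should then be delivered to the ortho carbon of the bis(methoxymethoxy)phenoxy ring, either by carboxylate-assisted palladation to a seven-membered acyl(aryl)palladacycle followed by reductive elimination, or by direct Friedel–Crafts attack of the arene on the acyl carbon with loss of zerovalent palladium; pivalate takes up the proton. The closest known reaction types are the palladium-catalysed carbonylative C–H cyclisations of ortho-halobiaryls to fluorenones and of ortho-halodiaryl ethers to xanthones, together with the alkoxycarbonylation of vinyl triflates under the same catalyst; new here is a vinyl triflate tethered to the arene through an enol-ether oxygen, which leads to a chromone. Ring C closes as a six-membered ring through the bonds C3–C4 and C4–C4a, the second one in a 6-exo-trig sense at the acyl carbon. No stereocentre is formed. Three selectivities are needed: CO insertion must precede direct C–H coupling of the vinylpalladium (which would close a five-membered benzofuran ring), and CO pressure with a cationic vinylpalladium should secure this; site selectivity on ring A is guaranteed because the two ortho positions are equivalent by symmetry and each is activated by two ortho oxygens and one para oxygen, while the position between the two MOM ethers is out of reach; and the ring-B C–Cl bond should stay intact because an electron-rich aryl chloride adds very slowly to this diphosphine complex at 90 °C. An E isomer carried over from step 9 cannot close directly, but its acyl complex is a push–pull enone that may equilibrate.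

Step 11
Reactants: 15 3-[3-chloro-4-methoxy-5-(methoxymethoxy)phenyl]-5,7-bis(methoxymethoxy)-4H-chromen-4-one
Product: 16 3-(3-chloro-5-hydroxy-4-methoxyphenyl)-5,7-dihydroxy-4H-chromen-4-one
Conditions: 3 M HCl, MeOH, 50 °C
Reagents that add atoms: none
Why: Acid-catalysed transacetalisation of the three MOM ethers to dimethoxymethane; the chromone, the methyl ether and the aryl chloride are stable, and no acid-labile group is present yet.

Step 12
Reactants: 17 2-methylbut-3-yn-2-ol
Product: 18 (E)-2-methyl-4-(4,4,5,5-tetramethyl-1,3,2-dioxaborolan-2-yl)but-3-en-2-ol
Conditions: B2pin2, CuCl (5 mol %), Xantphos (5 mol %), NaOt-Bu (10 mol %), MeOH (2 equiv), THF, rt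
Reagents that add atoms: bis(pinacolato)diboron, CC1(C)OB(OC1(C)C)B1OC(C)(C)C(C)(C)O1
Why: Copper-catalysed borylation of a terminal alkyne: syn addition of Cu–B places boron on the terminal carbon, away from the tertiary centre, and protonolysis by methanol with retention gives the E alkenylboronate; the free hydroxyl is tolerated.

Step 13
Reactants: 16 3-(3-chloro-5-hydroxy-4-methoxyphenyl)-5,7-dihydroxy-4H-chromen-4-one; 18 (E)-2-methyl-4-(4,4,5,5-tetramethyl-1,3,2-dioxaborolan-2-yl)but-3-en-2-ol
Product: 19 5,7-dihydroxy-3-{3-hydroxy-5-[(1E)-3-hydroxy-3-methylbut-1-en-1-yl]-4-methoxyphenyl}-4H-chromen-4-one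
Conditions: Pd(OAc)2 (5 mol %), SPhos (10 mol %), K3PO4 (5 equiv), 1,4-dioxane/H2O (4:1), 70 °C; work-up at pH 6 (phosphate buffer)
Reagents that add atoms: none
Why: Suzuki–Miyaura coupling in which the bulky, electron-rich biarylphosphine allows oxidative addition into the hindered C–Cl bond; transmetalation and reductive elimination retain the E geometry, and because nothing has to be deprotected afterwards the tertiary allylic alcohol never meets acid.

## Compound list

1 | 5-chlorovanillin (3-chloro-4-hydroxy-5-methoxybenzaldehyde) | COc1cc(C=O)cc(Cl)c1O | starting material
2 | 3-chloro-4,5-dihydroxybenzaldehyde | O=Cc1cc(O)c(O)c(Cl)c1 | intermediate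
3 | 3-chloro-5-hydroxy-4-methoxybenzaldehyde | COc1c(O)cc(C=O)cc1Cl | intermediate
4 | 3-chloro-4-methoxy-5-(methoxymethoxy)benzaldehyde | COCOc1cc(C=O)cc(Cl)c1OC | intermediate
5 | 1-[3-chloro-4-methoxy-5-(methoxymethoxy)phenyl]ethan-1-ol (racemic) | COCOc1cc(C(C)O)cc(Cl)c1OC | intermediate
6 | 1-[3-chloro-4-methoxy-5-(methoxymethoxy)phenyl]ethan-1-one | COCOc1cc(C(C)=O)cc(Cl)c1OC | intermediate
7 | ({1-[3-chloro-4-methoxy-5-(methoxymethoxy)phenyl]ethenyl}oxy)trimethylsilane | COCOc1cc(C(=C)O[Si](C)(C)C)cc(Cl)c1OC | intermediate
8 | 2-bromo-1-[3-chloro-4-methoxy-5-(methoxymethoxy)phenyl]ethan-1-one | COCOc1cc(C(=O)CBr)cc(Cl)c1OC | intermediate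
9 | phloroglucinol (benzene-1,3,5-triol) | Oc1cc(O)cc(O)c1 | starting material
10 | 3,5-bis(methoxymethoxy)phenol | COCOc1cc(O)cc(OCOC)c1 | intermediate
11 | 2-[3,5-bis(methoxymethoxy)phenoxy]-1-[3-chloro-4-methoxy-5-(methoxymethoxy)phenyl]ethan-1-one | COCOc1cc(OCC(=O)c2cc(Cl)c(OC)c(OCOC)c2)cc(OCOC)c1 | intermediate
12 | lithium (Z)-2-[3,5-bis(methoxymethoxy)phenoxy]-1-[3-chloro-4-methoxy-5-(methoxymethoxy)phenyl]ethen-1-olate | [Li+].[O-]/C(=C\Oc1cc(OCOC)cc(OCOC)c1)c1cc(Cl)c(OC)c(OCOC)c1 | intermediate
13 | (Z)-2-[3,5-bis(methoxymethoxy)phenoxy]-1-[3-chloro-4-methoxy-5-(methoxymethoxy)phenyl]ethenyl trifluoromethanesulfonate | FC(F)(F)S(=O)(=O)O/C(=C\Oc1cc(OCOC)cc(OCOC)c1)c1cc(Cl)c(OC)c(OCOC)c1 | intermediate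
14 | carbon monoxide | [C-]#[O+] | starting material
15 | 3-[3-chloro-4-methoxy-5-(methoxymethoxy)phenyl]-5,7-bis(methoxymethoxy)-4H-chromen-4-one | COCOc1cc(OCOC)c2c(c1)occ(-c1cc(Cl)c(OC)c(OCOC)c1)c2=O | intermediate
16 | 3-(3-chloro-5-hydroxy-4-methoxyphenyl)-5,7-dihydroxy-4H-chromen-4-one | COc1c(O)cc(-c2coc3cc(O)cc(O)c3c2=O)cc1Cl | intermediate
17 | 2-methylbut-3-yn-2-ol | C#CC(C)(C)O | starting material
18 | (E)-2-methyl-4-(4,4,5,5-tetramethyl-1,3,2-dioxaborolan-2-yl)but-3-en-2-ol | CC(C)(O)/C=C/B1OC(C)(C)C(C)(C)O1 | intermediate
19 | 5,7-dihydroxy-3-{3-hydroxy-5-[(1E)-3-hydroxy-3-methylbut-1-en-1-yl]-4-methoxyphenyl}-4H-chromen-4-one | COc1c(O)cc(-c2coc3cc(O)cc(O)c3c2=O)cc1/C=C/C(C)(C)O | target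

## Step count and least certain steps

Total step count: 13. Longest linear sequence: 11 steps (steps 1 to 6, 8 to 11 and 13, from 1 to 19). Steps 7 and 12 are single-step side branches.

**Step 10 (key step).**
- Risk: the acylpalladium may be intercepted before it reaches the arene, by adventitious water or by pivalate. If CO insertion lags, direct C–H coupling of the vinylpalladium without CO uptake may take over. The C–H acylation itself may be slow because the reacting carbon lies between two oxygen substituents, which leaves time for loss of the triflate group.
- Fallback (known chemistry): it sets out from 13 and returns at 15. Hydroxycarbonylation of the vinyl triflate (Pd(OAc)2, the same diphosphine, KOAc, CO at 1 atm, DMF, 60 °C, aqueous work-up) should give (2Z)-3-[3,5-bis(methoxymethoxy)phenoxy]-2-[3-chloro-4-methoxy-5-(methoxymethoxy)phenyl]prop-2-enoic acid F1. Activation as the mixed anhydride (trifluoroacetic anhydride, 2,6-lutidine, CH2Cl2, 0 °C) should then close ring C by intramolecular Friedel–Crafts acylation of the same symmetric carbon, giving 15. Any partial loss of MOM groups at this stage is harmless, because step 11 removes them all.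

**Step 9.**
- Risk: erosion of the enolate geometry, sluggish O-sulfonylation of the lithium enolate, and hydrolytic loss of the electron-rich enol triflate during purification.
- Fallback: it sets out from 11 and returns at 13. It separates the setting of geometry from the sulfonylation. Silylation of the sodium enolate (NaN(SiMe3)2, TBSCl, THF, −78 °C) should give the more robust tert-butyl({(Z)-2-[3,5-bis(methoxymethoxy)phenoxy]-1-[3-chloro-4-methoxy-5-(methoxymethoxy)phenyl]ethenyl}oxy)dimethylsilane F2. This can be purified and freed of any E isomer. Fluoride-triggered triflation (CsF, PhNTf2, 1,2-dimethoxyethane, rt) through the cesium enolate should then give 13.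

**Step 13.**
- Risk: slow oxidative addition into an electron-rich, ortho-substituted C–Cl bond of a substrate that is a triphenoxide under the conditions, binding of the catalyst by the phenoxides, protodeboronation of 18, and base-induced opening of ring C at C2.
- Fallback: it sets out from 16 and returns at 19. Acetylation (Ac2O, pyridine) should give 3-[3-(acetyloxy)-5-chloro-4-methoxyphenyl]-4-oxo-4H-chromene-5,7-diyl diacetate F3. Coupling with 18 under anhydrous conditions (Pd(OAc)2, SPhos, K3PO4, toluene, 80 °C) should give 3-{3-(acetyloxy)-5-[(1E)-3-hydroxy-3-methylbut-1-en-1-yl]-4-methoxyphenyl}-4-oxo-4H-chromene-5,7-diyl diacetate F4. Methanolysis (K2CO3, MeOH, rt) is a basic deprotection that the tertiary allylic alcohol tolerates. Any acetate lost during the coupling converges on 19 in this last operation.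

**Step 6.**
- Risk: premature hydrolysis of the silyl enol ether back to the ketone, double bromination, and release of acid that would attack the MOM ether.
- Fallback: it sets out from 4 (with 10) and returns at 11, avoiding the bromoketone altogether. Corey–Chaykovsky methylenation (Me3SI, NaH, DMSO/THF) should give 2-[3-chloro-4-methoxy-5-(methoxymethoxy)phenyl]oxirane F5 (racemic). Opening at the terminal carbon by the phenoxide of 10 (Cs2CO3, DMF, 80 °C) should give 2-[3,5-bis(methoxymethoxy)phenoxy]-1-[3-chloro-4-methoxy-5-(methoxymethoxy)phenyl]ethan-1-ol F6 (racemic). Oxidation with Dess–Martin periodinane (NaHCO3, CH2Cl2) should give 11. The regiochemistry of the epoxide opening is the weak point of this detour.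

## Further compounds

F1 | step 10 | (2Z)-3-[3,5-bis(methoxymethoxy)phenoxy]-2-[3-chloro-4-methoxy-5-(methoxymethoxy)phenyl]prop-2-enoic acid | OC(=O)/C(=C\Oc1cc(OCOC)cc(OCOC)c1)c1cc(Cl)c(OC)c(OCOC)c1
F2 | step 9 | tert-butyl({(Z)-2-[3,5-bis(methoxymethoxy)phenoxy]-1-[3-chloro-4-methoxy-5-(methoxymethoxy)phenyl]ethenyl}oxy)dimethylsilane | CC(C)(C)[Si](C)(C)O/C(=C\Oc1cc(OCOC)cc(OCOC)c1)c1cc(Cl)c(OC)c(OCOC)c1
F3 | step 13 | 3-[3-(acetyloxy)-5-chloro-4-methoxyphenyl]-4-oxo-4H-chromene-5,7-diyl diacetate | COc1c(OC(C)=O)cc(-c2coc3cc(OC(C)=O)cc(OC(C)=O)c3c2=O)cc1Cl
F4 | step 13 | 3-{3-(acetyloxy)-5-[(1E)-3-hydroxy-3-methylbut-1-en-1-yl]-4-methoxyphenyl}-4-oxo-4H-chromene-5,7-diyl diacetate | COc1c(OC(C)=O)cc(-c2coc3cc(OC(C)=O)cc(OC(C)=O)c3c2=O)cc1/C=C/C(C)(C)O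
F5 | step 6 | 2-[3-chloro-4-methoxy-5-(methoxymethoxy)phenyl]oxirane (racemic) | COCOc1cc(C2CO2)cc(Cl)c1OC
F6 | step 6 | 2-[3,5-bis(methoxymethoxy)phenoxy]-1-[3-chloro-4-methoxy-5-(methoxymethoxy)phenyl]ethan-1-ol (racemic) | COCOc1cc(OCC(O)c2cc(Cl)c(OC)c(OCOC)c2)cc(OCOC)c1
A1 | alternative 1 | methyl 8-[3-bromo-4-methoxy-5-(methoxymethoxy)phenyl]-3,5,7-trioxooctanoate | COC(=O)CC(=O)CC(=O)CC(=O)Cc1cc(Br)c(OC)c(OCOC)c1
A2 | alternative 1 | 2-[3-bromo-4-methoxy-5-(methoxymethoxy)phenyl]-1-(2,4,6-trihydroxyphenyl)ethanone | Oc1cc(O)c(C(=O)Cc2cc(Br)c(OC)c(OCOC)c2)c(O)c1
A3 | alternative 2 | 2-hydroxy-4,6-bis(methoxymethoxy)benzaldehyde | COCOc1cc(O)c(C=O)c(OCOC)c1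
A4 | alternative 2 | {[3-bromo-4-methoxy-5-(methoxymethoxy)phenyl]ethynyl}(trimethyl)silane | C[Si](C)(C)C#Cc1cc(Br)c(OC)c(OCOC)c1
A5 | alternative 2 | 3-[3-bromo-4-methoxy-5-(methoxymethoxy)phenyl]-5,7-bis(methoxymethoxy)-2-(trimethylsilyl)-4H-chromen-4-one | COCOc1cc(OCOC)c2c(c1)oc([Si](C)(C)C)c(-c1cc(Br)c(OC)c(OCOC)c1)c2=O
A6 | alternative 3 | (2Z)-3-[3,5-bis(benzyloxy)phenoxy]-2-[3-(benzyloxy)-5-bromo-4-methoxyphenyl]prop-2-enoic acid | OC(=O)/C(=C\Oc1cc(OCc2ccccc2)cc(OCc2ccccc2)c1)c1cc(Br)c(OC)c(OCc2ccccc2)c1
A7 | alternative 3 | 5,7-bis(benzyloxy)-3-[3-(benzyloxy)-5-bromo-4-methoxyphenyl]-4H-chromen-4-one | O=c1c(-c2cc(Br)c(OC)c(OCc3ccccc3)c2)coc2cc(OCc3ccccc3)cc(OCc3ccccc3)c12
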